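Remark on the chemistry: 1-(2-hydroxy-3,4,6-trimethoxyphenyl)ethan-1-one is assumed to be a catalogue compound (otherwise one acetylation/ortho-demethylation step from 1,2,3,5-tetramethoxybenzene). Flavan locants are used throughout, unprimed for the aromatic flavan-4-ol half (unit A) and double-primed for the dearomatised half (unit B); the target is then (2S,4R,2''S,8''S,8a''S).

## Structural features

The target is a dimer of one C15 unit, a 5,7,8-trioxygenated 2-phenylchroman. Unit A is an intact (2S,4R)-2,4-trans-flavan-4-ol with a hexasubstituted benzo ring; unit B has its benzo ring dearomatised to a cross-conjugated dienone (C5''=O, C6''=C7''-OMe, C4a''=C4''). The halves are joined twice, by C6–C8'' and by O5–C8a'', which closes a cis-fused 2,3-dihydrobenzofuran. C8a'' is an O,O-ketal carbon (O1'' and O5) common to the dihydropyran, the cyclohexenone and the dihydrofuran, and C8'' is a fully substituted carbon bearing OMe and the aryl group. These two adjacent stereocentres are tied to each other by the cis fusion; the open question is their sense relative to C2'', which is 1,3 to C8a'' across O1'' (aryloxy trans to phenyl) but 1,4 to C8'', while C2 and C4 of unit A are remote. Fragile groups are the aryl/alkyl ketal, the tertiary benzylic methyl ether, the β-methoxy enone and the C4 carbinol on a phloroglucinol-type ring, which ionises easily (to an ortho-quinone methide when O5 is free). The real difficulty is the C8''/C8a'' pair: any union that forms C6–C8'' first sets C8'' on a flat ring four atoms from the only centre that could control it. The key step exploits the fact that, at the quinone oxidation level of unit B, O1''–C8a''=C4a''–C4''(OAc) is a glycal-like enol ether with an allylic leaving group, conjugated to C5''=O. An oxygen nucleophile can therefore enter at C8a'', next to C2'', with transposition of the double bond to C4a''=C4'', which is the enone of the target.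

## Logic of the disconnections

16 to 15: the C4–O bond of unit A is cut back to C4–H. An oxygen at C4 would ionise in the acid-mediated ring closure and, beside a free O5 under base, would give an ortho-quinone methide; as CH2 the position is inert and the unit A fragment becomes trivial. The forward step must oxidise one benzylic C–H selectively and deliver oxygen trans to the 2-phenyl group.

15 to 14: the O–CH3 bond at C8'' is cut. This leaves the C8'' oxygen as the carbonyl oxygen of the preceding ring closure. The forward step must alkylate a hindered tertiary alcohol without touching the vinylogous ester.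

14 to 13: the C6–C8'' bond is cut, opening the dihydrofuran. In 13 the aryl ring hangs from the ketal oxygen beside a C8'' ketone, so the bond forms intramolecularly and only on the face of the ketal oxygen. C8'' then needs no control of its own. The forward step must favour attack at the ketone over the enone terminus C4''.

13 to 12 and 9 (key disconnection): the O5–C8a'' bond is cut with transposition of C4a''=C4'' back to C8a''=C4a'' and return of a leaving group to C4''. This separates the target into two monocyclic-core flavans of equal size and places the first new stereocentre (C8a'') next to C2''. The forward step must be an oxygen attack at a fully substituted alkoxy-bearing quinone carbon, site-selective against C7'' and face-selective.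

9 to 8, 7 and 6: the two quinone C=O bonds go back to para-disposed methoxy groups, the acetate to an inverted carbinol, the carbinol to the ketone. The 4''-acetate must be trans to the 2''-phenyl group so that it is axial when the nucleophile enters trans to phenyl.

12 to 10 and 6: the C4 methylene goes back to the ketone, the free O5 to the peri methoxy group. Both halves thus converge on 6, so C2 and C2'' are set once.

6 to 4 and 5, and 4 to 1 and 2: the C2–phenyl bond is cut as an enantioselective conjugate addition to a chromone, whose pyranone carbon C2 comes from a one-carbon amide acetal and an ortho-hydroxyacetophenone.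

## Other disconnections considered

Alternative 1: (first to mind, biomimetic) Cut C6–C8'' and O5–C8a'' together at the phenol oxidation level. Forward: the monomer (2S,4R)-7,8-dimethoxy-2-phenylchromane-4,5-diol A1 would be oxidised (PhI(OAc)2, MeOH) to the quinone monoketal (2S,4R)-4-hydroxy-7,8,8-trimethoxy-2-phenyl-2,3,4,8-tetrahydro-5H-chromen-5-one A2 and coupled under acid with a second molecule of A1 (C6 attacks C8'', O5 adds to C8a'', water is lost from C4''). Ground for preferring the chosen plan: here C8'' is made first, by intermolecular attack on a flat cation four atoms from C2'', and the ketal can only follow it, so nothing in the substrate differentiates the faces. A1 is in addition an ortho-quinone methide precursor as nucleophile and as electrophile, so self-condensation through C4 competes. The chosen plan makes C8a'' first, where C2'' has leverage, and uses partners that cannot form quinone methides.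

Alternative 2: Cut C6–C8'' as aryl carbanion plus quinone carbonyl. Forward: (2S)-7,8-dimethoxy-5-(methoxymethoxy)-2-phenylchromane A4 would be lithiated at C6 and added to the C8'' carbonyl of (2S)-7-methoxy-2-phenyl-3,4-dihydro-2H-chromene-5,8-dione A3; O-methylation would give the para-quinol ether (2S,8S)-8-[(2S)-7,8-dimethoxy-5-(methoxymethoxy)-2-phenylchroman-6-yl]-7,8-dimethoxy-2-phenyl-2,3,4,8-tetrahydro-5H-chromen-5-one A5; acid would free O5 for oxa-Michael closure, and a dehydrogenation would install C4a''=C4''. Ground: the regiochemistry of the 1,2-addition is dependable, but the stereochemical blind spot is the same (C8'' first, remote from C2''). The oxa-Michael closure has two competing β-alkoxy termini (C7'' and C8a'') without an irreversible exit, and a protecting group and a late dehydrogenation add steps.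

Alternative 3: Build the hexasubstituted benzo ring of unit A last, cutting C7–C8, C5–C6 and C4a–C5 (Dötz benzannulation). Forward: the carbene complex pentacarbonyl{[(2S,4R)-4-(tert-butyldimethylsilyloxy)-2-phenyl-3,4-dihydro-2H-pyran-6-yl](methoxy)methylidene}chromium A6, (CO)5Cr=C(OMe)R, would react with the alkynyl ether (2S,8S)-7,8-dimethoxy-8-(methoxyethynyl)-2-phenyl-2,3,4,8-tetrahydro-5H-chromen-5-one A7 and CO to give the 4-methoxyphenol ring, with the new 5-OH beside the C8'' substituent ready to close the ketal. Ground: the insertion would have to place the methoxy-bearing alkyne carbon next to the carbene carbon, against the electronic preference of donor-substituted alkynes. The quaternary carbon of A7 would still come from an unselective 1,2-addition to A3, and A6 needs its own enantioselective synthesis. The ring construction is elegant for the substitution pattern but gives no control over the C8''/C8a'' pair.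

Key step: step 8

## Route

Step 1
Reactants: 1 1-(2-hydroxy-3,4,6-trimethoxyphenyl)ethan-1-one; 2 N,N-dimethylformamide dimethyl acetal
Product: 4 5,7,8-trimethoxy-4H-chromen-4-one, via enaminone 3 (not isolated)
Conditions: 2 (2 equiv), toluene, 110 °C; then conc. HCl, CH2Cl2, rt
Reagents that add atoms: none
Why: Condensation of the methyl ketone with the amide acetal gives the β-dimethylamino enone, and acid-induced conjugate addition of the ortho-phenol with loss of dimethylamine closes the pyranone (enaminone route to chromones); the single free phenol of 1 fixes the 5,7,8-pattern.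

Step 2
Reactants: 4 5,7,8-trimethoxy-4H-chromen-4-one; 5 phenylboronic acid
Product: 6 (2S)-5,7,8-trimethoxy-2-phenylchroman-4-one
Conditions: Pd(OCOCF3)2 (5 mol %), (R)-4-tert-butyl-2-(pyridin-2-yl)-4,5-dihydrooxazole (6 mol %), NH4PF6, H2O, ClCH2CH2Cl, 60 °C
Reagents that add atoms: none
Why: Catalytic asymmetric conjugate addition of an arylboronic acid to a chromone (aryl transfer to cationic divalent palladium, carbopalladation of C2=C3, protonolysis of the palladium enolate); C2 is set by the pyridine-oxazoline ligand, whose antipode is chosen (by analogy with cyclic enones) so that phenyl enters the face giving 2S.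

Step 3
Reactants: 6 (2S)-5,7,8-trimethoxy-2-phenylchroman-4-one
Product: 7 (2S,4S)-5,7,8-trimethoxy-2-phenylchroman-4-ol
Conditions: NaBH4, MeOH/THF, 0 °C
Reagents that add atoms: none
Why: Borohydride adds pseudo-axially to the C4 carbonyl of the half-chair with equatorial 2-phenyl and should give the equatorial, 2,4-cis alcohol; a short reaction at 0 °C avoids base-induced ring opening at C2.

Step 4
Reactants: 7 (2S,4S)-5,7,8-trimethoxy-2-phenylchroman-4-ol
Product: 8 (2S,4R)-5,7,8-trimethoxy-2-phenylchroman-4-yl acetate
Conditions: AcOH, PPh3, DIAD, toluene, -20 °C to rt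
Reagents that add atoms: acetic acid, CC(=O)O
Why: Mitsunobu esterification inverts C4 to the 2,4-trans acetate; any leakage through the stabilised benzylic cation should converge on the same isomer, because the cation is captured pseudo-axially, away from the peri 5-OMe.

Step 5
Reactants: 8 (2S,4R)-5,7,8-trimethoxy-2-phenylchroman-4-yl acetate
Product: 9 (2S,4R)-7-methoxy-5,8-dioxo-2-phenyl-3,4,5,8-tetrahydro-2H-chromen-4-yl acetate
Conditions: (NH4)2Ce(NO3)6 (2.5 equiv), MeCN/H2O, 0 °C, short reaction time
Reagents that add atoms: water, O
Why: Oxidative demethylation of the para-disposed 5- and 8-methoxy groups by tetravalent cerium (arene radical cation, ipso attack of water, loss of methanol) gives the para-quinone; 7-OMe and O1 have no para oxygen partner, and C2 and C4 are untouched.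

Step 6
Reactants: 6 (2S)-5,7,8-trimethoxy-2-phenylchroman-4-one
Product: 10 (2S)-5-hydroxy-7,8-dimethoxy-2-phenylchroman-4-one
Conditions: BCl3, CH2Cl2, -78 to -20 °C; then aq. NaHCO3
Reagents that add atoms: none
Why: Boron chelation between C4=O and the peri 5-OMe directs chloride to that methyl group only (selective peri-demethylation of aryl ketones); the low temperature guards against Lewis-acid ring opening at C2.

Step 7
Reactants: 10 (2S)-5-hydroxy-7,8-dimethoxy-2-phenylchroman-4-one
Product: 12 (2S)-7,8-dimethoxy-2-phenylchroman-5-ol, via cis-flavan-4,5-diol 11 (not isolated)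
Conditions: NaBH4, THF/MeOH, 0 °C; aqueous work-up; then Et3SiH (5 equiv), CF3CO2H, CH2Cl2, -40 to 0 °C
Reagents that add atoms: none
Why: Borohydride reduction gives the 2-hydroxybenzylic alcohol, which ionises under acid to the ortho-quinone methide/benzylic cation and is reduced by the silane (ionic hydrogenation); C2 is not involved.

Step 8
Reactants: 12 (2S)-7,8-dimethoxy-2-phenylchroman-5-ol; 9 (2S,4R)-7-methoxy-5,8-dioxo-2-phenyl-3,4,5,8-tetrahydro-2H-chromen-4-yl acetate
Product: 13 (2S,8aS)-8a-{[(2S)-7,8-dimethoxy-2-phenylchroman-5-yl]oxy}-7-methoxy-2-phenyl-2,3-dihydro-5H-chromene-5,8(8aH)-dione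
Conditions: 12, Cs2CO3 (1.1 equiv), 4 Å molecular sieves, MeCN, -20 °C; then 9, -20 to 0 °C, argon, dark
Reagents that add atoms: none
Why: Proposed new method: the caesium phenoxide of 12 adds reversibly, through oxygen, to the two alkoxy-bearing β-carbons (C7'' and C8a'') of the doubly vinylogous ester of 9, and only the C8a'' adduct has a β-acetoxy group (on C4''), so its enolate collapses irreversibly by E1cB loss of acetate to the C4a''=C4'' enone; this is an overall syn SN2' displacement whose closest known relatives are the Ferrier-type allylic transposition of glycal 3-esters with phenols and the SN2' etherification of Morita-Baylis-Hillman acetates, neither shown on an alkoxyquinone. No ring is closed, but the step joins the two halves and creates the O,O-ketal carbon C8a'' that will be common to three rings. C8a'' is the only new stereocentre: in the adduct the nearly planar six-membered carbocycle holds C8'' pseudo-equatorial and the aryloxy group pseudo-axial on the pyran chair, so a low-energy adduct requires entry trans to the equatorial 2''-phenyl group. On that face the trans 4''-acetate is axial, parallel to the enolate π system and ready to leave, whereas the adduct from the other face has an equatorial acetate and a 1,3-diaxial phenyl/aryloxy clash and can only revert. The step needs oxygen rather than carbon attack of the ambident phenoxide (caesium phenoxide in an aprotic solvent; every adduct without a leaving group reverts), C8a'' rather than C7'' attack (position of the leaving group; loss of methoxide from the C7'' adduct is slow) and survival of the quinone toward electron transfer and tautomerisation (low temperature, no light, no oxygen).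

Step 9
Reactants: 13 (2S,8aS)-8a-{[(2S)-7,8-dimethoxy-2-phenylchroman-5-yl]oxy}-7-methoxy-2-phenyl-2,3-dihydro-5H-chromene-5,8(8aH)-dione
Product: 14 8''-O-demethyl-4-deoxy-6''-demethoxyneocalycopterone, the (2S,2''S,8''S,8a''S) tertiary carbinol with CH2 at C4 and OH at C8''
Conditions: Sc(OTf)3 (10 mol %), CH2Cl2, -40 to 0 °C
Reagents that add atoms: none
Why: Intramolecular Friedel-Crafts hydroxyalkylation of an α-aryloxy ketone (the benzofuran cyclodehydration, interrupted because C8a'' carries no hydrogen): C6, ortho to the ketal oxygen and to OMe and para to the chroman oxygen, attacks the C8'' ketone activated by chelation with 7''-OMe in a 5-exo-trig closure. The aryl ring is tethered through the axial ketal oxygen, so C6 can reach C8'' only from that face and the cis-fused (8''S) carbinol is the only strain-free outcome.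

Step 10
Reactants: 14 8''-O-demethyl-4-deoxy-6''-demethoxyneocalycopterone
Product: 15 4-deoxy-6''-demethoxyneocalycopterone, (2S,2''S,8''S,8a''S)
Conditions: MeOTf, 2,6-di-tert-butyl-4-methylpyridine, CH2Cl2, 0 °C to rt
Reagents that add atoms: methyl trifluoromethanesulfonate, COS(=O)(=O)C(F)(F)F
Why: O-alkylation of a hindered tertiary alcohol with methyl triflate and a non-nucleophilic pyridine base; 14 has no other hydroxyl group and no bond to a stereocentre is broken.

Step 11
Reactants: 15 4-deoxy-6''-demethoxyneocalycopterone
Product: 16 6''-demethoxyneocalycopterone, (2S,4R,2''S,8''S,8a''S)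
Conditions: DDQ (1.1 equiv), CH2Cl2/H2O (18:1), 0 °C
Reagents that add atoms: water, O
Why: DDQ-mediated benzylic oxidation of a flavan at C4: hydride is abstracted from the only C–H that is benzylic to the arene bearing two ortho oxygens and a para methoxy group, and water captures the cation pseudo-axially, trans to the equatorial 2-phenyl group and out of the plane of the peri furan oxygen (4R). The remaining C4–H then lies near the arene plane and should resist a second abstraction.

## Compound list

1 | 1-(2-hydroxy-3,4,6-trimethoxyphenyl)ethan-1-one | CC(=O)c1c(O)c(OC)c(OC)cc1OC | starting material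
2 | N,N-dimethylformamide dimethyl acetal | COC(OC)N(C)C | starting material
3 | (E)-3-(dimethylamino)-1-(2-hydroxy-3,4,6-trimethoxyphenyl)prop-2-en-1-one (enaminone) | CN(C)/C=C/C(=O)c1c(O)c(OC)c(OC)cc1OC | intermediate (not isolated)
4 | 5,7,8-trimethoxy-4H-chromen-4-one | COc1cc(OC)c(OC)c2occc(=O)c12 | intermediate
5 | phenylboronic acid | OB(O)c1ccccc1 | starting material
6 | (2S)-5,7,8-trimethoxy-2-phenylchroman-4-one | COc1cc(OC)c(OC)c2c1C(=O)C[C@@H](c1ccccc1)O2 | intermediate
7 | (2S,4S)-5,7,8-trimethoxy-2-phenylchroman-4-ol | COc1cc(OC)c(OC)c2c1[C@@H](O)C[C@@H](c1ccccc1)O2 | intermediate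
8 | (2S,4R)-5,7,8-trimethoxy-2-phenylchroman-4-yl acetate | COc1cc(OC)c(OC)c2c1[C@H](OC(C)=O)C[C@@H](c1ccccc1)O2 | intermediate
9 | (2S,4R)-7-methoxy-5,8-dioxo-2-phenyl-3,4,5,8-tetrahydro-2H-chromen-4-yl acetate | COC1=CC(=O)C2=C(C1=O)O[C@H](c1ccccc1)C[C@H]2OC(C)=O | intermediate
10 | (2S)-5-hydroxy-7,8-dimethoxy-2-phenylchroman-4-one | COc1cc(O)c2c(c1OC)O[C@H](c1ccccc1)CC2=O | intermediate
11 | (2S,4S)-7,8-dimethoxy-2-phenylchromane-4,5-diol (cis-flavan-4,5-diol) | COc1cc(O)c2c(c1OC)O[C@H](c1ccccc1)C[C@@H]2O | intermediate (not isolated)
12 | (2S)-7,8-dimethoxy-2-phenylchroman-5-ol | COc1cc(O)c2c(c1OC)O[C@H](c1ccccc1)CC2 | intermediate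
13 | (2S,8aS)-8a-{[(2S)-7,8-dimethoxy-2-phenylchroman-5-yl]oxy}-7-methoxy-2-phenyl-2,3-dihydro-5H-chromene-5,8(8aH)-dione | COC1=CC(=O)C2=CC[C@@H](c3ccccc3)O[C@@]2(Oc2cc(OC)c(OC)c3c2CC[C@@H](c2ccccc2)O3)C1=O | intermediate
14 | 8''-O-demethyl-4-deoxy-6''-demethoxyneocalycopterone, (2S,2''S,8''S,8a''S) | COC1=CC(=O)C2=CC[C@@H](c3ccccc3)O[C@]23Oc2c4c(c(OC)c(OC)c2[C@]13O)O[C@H](c1ccccc1)CC4 | intermediate
15 | 4-deoxy-6''-demethoxyneocalycopterone, (2S,2''S,8''S,8a''S) | COC1=CC(=O)C2=CC[C@@H](c3ccccc3)O[C@]23Oc2c4c(c(OC)c(OC)c2[C@]13OC)O[C@H](c1ccccc1)CC4 | intermediate
16 | 6''-demethoxyneocalycopterone, (2S,4R,2''S,8''S,8a''S) | COC1=CC(=O)C2=CC[C@@H](c3ccccc3)O[C@]23Oc2c4c(c(OC)c(OC)c2[C@]13OC)O[C@H](c1ccccc1)C[C@H]4O | target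

## Step count and least certain steps

Total: 11 steps. Longest linear sequence: 9 steps (steps 1, 2, 3, 4, 5, 8, 9, 10, 11); the second branch (steps 6 and 7) joins at step 8.

Step 8 (key step, new method). Most likely to go wrong: electron transfer from the electron-rich phenoxide to the quinone, base-induced tautomerisation or elimination of the quinone acetate, or carbon attack of the phenoxide may outrun the oxygen addition-elimination at the hindered C8a''. Fallback with known chemistry, setting out from 11 (used crude from step 7) and 12 and returning at 15: 11 would be oxidised with PhI(OAc)2 in MeOH at 0 °C to the para-quinone monoketal (2S,4S)-4-hydroxy-7,8,8-trimethoxy-2-phenyl-2,3,4,8-tetrahydro-5H-chromen-5-one F1. F1 and 12 would then be combined under acid (BF3·OEt2, CH2Cl2, -40 °C) in a phenol/quinone-monoketal (3+2) coupling, in which C6 displaces one methoxy group at C8'', O5 closes onto C8a'' and water is lost from C4'', giving 15 directly. In this fallback C8'' is formed first, so the facial selectivity is not secured by the substrate and the C8''/C8a'' diastereomer would have to be separated.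

Step 9. Most likely to go wrong: attack of C6 on the enone terminus C4'' (six-membered closure after activation of the C5'' carbonyl), or Lewis-acid ionisation of the aryl ketal followed by return through carbon. Fallback from 13 to 15 (no new compound: F0): the C8'' ketone, the only carbonyl that can ketalise, would be turned into a methoxycarbenium ion with MeOSiMe3 and catalytic Me3SiOTf in CH2Cl2 at -78 °C and trapped by C6. This activates C8'' specifically and delivers the methyl ether 15 in the same operation, bypassing 14.

Step 11. Most likely to go wrong: over-oxidation of the new carbinol to the C4 ketone, or loss of a C3 proton from the cation. Fallback from 15 to 16: dehydrogenation with DDQ in dry dioxane would be run on purpose to the 2H-chromene 3,4-didehydro-4-deoxy-6''-demethoxyneocalycopterone F2. After removal of the oxidant, dilute acid in wet THF would hydrate F2 through the same C4 cation, so that the alcohol forms with trans capture of water and with no oxidant present.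

Step 10. Most likely to go wrong: competing O-methylation of the vinylogous ester carbonyl, or sluggish alkylation of the hindered tertiary alcohol. Fallback from 14 to 15 (no new compound: F0): SN1 etherification with catalytic camphorsulfonic acid in MeOH over 3 Å molecular sieves. The C8'' cation, held coplanar with the trioxygenated arene by the five-membered ring, would be captured by methanol on the convex face, which keeps the cis fusion.

Step 2. Most likely to go wrong: low reactivity of the electron-rich, peri-substituted chromone, so that protodeboronation outruns insertion, or incomplete enantiocontrol. Fallback from 1, returning at 6: Claisen-Schmidt condensation of 1 with benzaldehyde (KOH, EtOH) would give (E)-1-(2-hydroxy-3,4,6-trimethoxyphenyl)-3-phenylprop-2-en-1-one F3, and oxa-Michael cyclisation (NaOAc, EtOH, reflux) would give racemic 5,7,8-trimethoxy-2-phenylchroman-4-one F4. Kinetic resolution by asymmetric transfer hydrogenation (RuCl(TsDPEN)(p-cymene), HCO2H/Et3N, with the catalyst antipode that consumes the 2R ketone) would reduce one enantiomer to (2R,4R)-5,7,8-trimethoxy-2-phenylchroman-4-ol F5 and leave 6.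

## Further compounds

F1 | step 8 | (2S,4S)-4-hydroxy-7,8,8-trimethoxy-2-phenyl-2,3,4,8-tetrahydro-5H-chromen-5-one | COC1=CC(=O)C2=C(O[C@H](c3ccccc3)C[C@@H]2O)C1(OC)OC
F0 | step 9 | none | none
F2 | step 11 | 3,4-didehydro-4-deoxy-6''-demethoxyneocalycopterone (2H-chromene in unit A) | COC1=CC(=O)C2=CC[C@@H](c3ccccc3)O[C@]23Oc2c4c(c(OC)c(OC)c2[C@]13OC)O[C@H](c1ccccc1)C=C4
F0 | step 10 | none | none
F3 | step 2 | (E)-1-(2-hydroxy-3,4,6-trimethoxyphenyl)-3-phenylprop-2-en-1-one | COc1cc(OC)c(OC)c(O)c1C(=O)/C=C/c1ccccc1
F4 | step 2 | racemic 5,7,8-trimethoxy-2-phenylchroman-4-one | COc1cc(OC)c(OC)c2c1C(=O)CC(c1ccccc1)O2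
F5 | step 2 | (2R,4R)-5,7,8-trimethoxy-2-phenylchroman-4-ol | COc1cc(OC)c(OC)c2c1[C@H](O)C[C@H](c1ccccc1)O2
A1 | alternative 1 | (2S,4R)-7,8-dimethoxy-2-phenylchromane-4,5-diol | Oc1cc(OC)c(OC)c2c1[C@H](O)C[C@@H](c1ccccc1)O2
A2 | alternative 1 | (2S,4R)-4-hydroxy-7,8,8-trimethoxy-2-phenyl-2,3,4,8-tetrahydro-5H-chromen-5-one | COC1=CC(=O)C2=C(O[C@H](c3ccccc3)C[C@H]2O)C1(OC)OC
A3 | alternative 2 | (2S)-7-methoxy-2-phenyl-3,4-dihydro-2H-chromene-5,8-dione | COC1=CC(=O)C2=C(C1=O)O[C@H](c1ccccc1)CC2
A4 | alternative 2 | (2S)-7,8-dimethoxy-5-(methoxymethoxy)-2-phenylchromane | COCOc1cc(OC)c(OC)c2c1CC[C@@H](c1ccccc1)O2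
A5 | alternative 2 | (2S,8S)-8-[(2S)-7,8-dimethoxy-5-(methoxymethoxy)-2-phenylchroman-6-yl]-7,8-dimethoxy-2-phenyl-2,3,4,8-tetrahydro-5H-chromen-5-one | COCOc1c2c(c(OC)c(OC)c1[C@]1(OC)C(OC)=CC(=O)C3=C1O[C@H](c1ccccc1)CC3)O[C@H](c1ccccc1)CC2
A6 | alternative 3 | pentacarbonyl{[(2S,4R)-4-(tert-butyldimethylsilyloxy)-2-phenyl-3,4-dihydro-2H-pyran-6-yl](methoxy)methylidene}chromium | COC(=[Cr](=C=O)(=C=O)(=C=O)(=C=O)=C=O)C1=C[C@H](O[Si](C)(C)C(C)(C)C)C[C@@H](c2ccccc2)O1
A7 | alternative 3 | (2S,8S)-7,8-dimethoxy-8-(methoxyethynyl)-2-phenyl-2,3,4,8-tetrahydro-5H-chromen-5-one | COC#C[C@]1(OC)C(OC)=CC(=O)C2=C1O[C@H](c1ccccc1)CC2
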